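**Retrosynthetic overview**
1. The target is two identical gigantol halves on one CH2. The last step is global hydrogenolysis of its tetra-O-benzyl ether.
2. Key disconnection: the central aryl–CH2 bond leads back to a benzyl arenecarboxylate made from an "acid half" and an "alcohol half". In the forward sense, a new Pd/Ag-catalysed CO2 extrusion puts the CH2 on the carbon that carried the carboxyl group (between OH and side chain). Phenol/formaldehyde chemistry cannot single out this site from the other activated ring positions.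
3. Both halves come from one common bibenzyl methyl ester (LiAlH4 reduction or saponification) and are rejoined by Mitsunobu esterification.
4. The bibenzyl CH2–CH2 bond comes from lateral lithiation of O-benzyl methyl everninate and alkylation with O-benzylvanillyl bromide. The OH/OMe pattern comes from chelation-controlled 4-O-methylation of methyl orsellinate.
5. No ring is formed. All four benzene rings are bought (methyl orsellinate twice, O-benzylvanillyl alcohol twice).

Assumption: the SMILES contains no stereocentre and the molecule is achiral (two identical halves on one CH2), so "single enantiomer" requires no stereocontrol and the constitution is made as drawn.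

**Step 1**
Reactants: 1 methyl 2,4-dihydroxy-6-methylbenzoate (methyl orsellinate)
Product: 2 methyl 2-hydroxy-4-methoxy-6-methylbenzoate
Conditions: MeI (1.1 equiv), K2CO3 (1.1 equiv), acetone, 40 °C
Reagents that add atoms: iodomethane, CI
Why: Williamson ether synthesis in which the 2-OH is hydrogen-bonded to the ester carbonyl, so one equivalent of MeI alkylates only the free 4-OH.

**Step 2**
Reactants: 2 methyl 2-hydroxy-4-methoxy-6-methylbenzoate
Product: 3 methyl 2-(benzyloxy)-4-methoxy-6-methylbenzoate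
Conditions: BnBr (1.3 equiv), K2CO3 (2 equiv), DMF, 60 °C
Reagents that add atoms: benzyl bromide, BrCc1ccccc1
Why: Williamson ether synthesis under more forcing conditions alkylates the chelated phenol, and benzyl is chosen so that all phenol protecting groups are removed in one final hydrogenolysis.

**Step 3**
Reactants: 4 [4-(benzyloxy)-3-methoxyphenyl]methanol
Product: 5 1-(benzyloxy)-4-(bromomethyl)-2-methoxybenzene
Conditions: PBr3 (0.4 equiv), Et2O, 0 °C, used crude at once
Reagents that add atoms: phosphorus tribromide, BrP(Br)Br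
Why: SN2 bromination of a primary benzylic alcohol with PBr3, which leaves the aryl ethers untouched.

**Step 4**
Reactants: 3 methyl 2-(benzyloxy)-4-methoxy-6-methylbenzoate; 5 1-(benzyloxy)-4-(bromomethyl)-2-methoxybenzene
Product: 7 methyl 2-(benzyloxy)-6-{2-[4-(benzyloxy)-3-methoxyphenyl]ethyl}-4-methoxybenzoate, via benzylic lithium species 6 (not isolated)
Conditions: LDA (commercial solution, 1.15 equiv), THF, −78 °C, 15 min; then 5 (1.2 equiv), −78 to −20 °C
Reagents that add atoms: none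
Why: Lateral lithiation of an ortho-toluate followed by SN2 alkylation works because the ester acidifies the ortho-methyl group, its two ortho substituents slow self-condensation, and LDA at −78 °C does not deprotonate the benzyl ethers.

**Step 5**
Reactants: 7 methyl 2-(benzyloxy)-6-{2-[4-(benzyloxy)-3-methoxyphenyl]ethyl}-4-methoxybenzoate
Product: 8 (2-(benzyloxy)-6-{2-[4-(benzyloxy)-3-methoxyphenyl]ethyl}-4-methoxyphenyl)methanol
Conditions: LiAlH4 (1.5 equiv), THF, 0 °C to reflux; Fieser work-up, kept acid-free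
Reagents that add atoms: none
Why: LiAlH4 ester reduction is small and reactive enough for the di-ortho-substituted ester and spares all ethers.

**Step 6**
Reactants: 7 methyl 2-(benzyloxy)-6-{2-[4-(benzyloxy)-3-methoxyphenyl]ethyl}-4-methoxybenzoate
Product: 10 2-(benzyloxy)-6-{2-[4-(benzyloxy)-3-methoxyphenyl]ethyl}-4-methoxybenzoic acid, via potassium carboxylate 9 (not isolated)
Conditions: KOH (10 equiv), DMSO/H2O 4:1, 100 °C; then 1 M HCl, 0 °C, to pH 3
Reagents that add atoms: potassium hydroxide, [K+].[OH-]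
Why: Saponification with poorly solvated hydroxide in DMSO overcomes the hindrance of the ester, the ethers are inert to base, and cold acidification avoids protodecarboxylation.

**Step 7**
Reactants: 8 (2-(benzyloxy)-6-{2-[4-(benzyloxy)-3-methoxyphenyl]ethyl}-4-methoxyphenyl)methanol; 10 2-(benzyloxy)-6-{2-[4-(benzyloxy)-3-methoxyphenyl]ethyl}-4-methoxybenzoic acid
Product: 12 (2-(benzyloxy)-6-{2-[4-(benzyloxy)-3-methoxyphenyl]ethyl}-4-methoxyphenyl)methyl 2-(benzyloxy)-6-{2-[4-(benzyloxy)-3-methoxyphenyl]ethyl}-4-methoxybenzoate, via alkoxyphosphonium carboxylate 11 (not isolated)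
Conditions: PPh3 (1.3 equiv), DIAD (1.3 equiv), toluene/THF, 0 °C to rt
Reagents that add atoms: none
Why: In the Mitsunobu esterification the carboxylate attacks the activated primary benzylic carbon, so the hindered acyl carbon is never attacked and the near-neutral medium spares the acid-labile 2,4-dialkoxybenzyl alcohol.

**Step 8**
Reactants: 12 (2-(benzyloxy)-6-{2-[4-(benzyloxy)-3-methoxyphenyl]ethyl}-4-methoxyphenyl)methyl 2-(benzyloxy)-6-{2-[4-(benzyloxy)-3-methoxyphenyl]ethyl}-4-methoxybenzoate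
Product: 17 bis(2-(benzyloxy)-6-{2-[4-(benzyloxy)-3-methoxyphenyl]ethyl}-4-methoxyphenyl)methane, via benzylpalladium carboxylate 13 (not isolated), via silver carboxylate 14 (not isolated), via arylsilver 15 (not isolated), via aryl(benzyl)palladium 16 (not isolated)
Conditions: Pd2(dba)3 (2.5 mol %), DPEphos (6 mol %), AgOAc (10 mol %), 3 Å MS, NMP (0.05 M), 120 °C, argon
Reagents that add atoms: none
Why: Proposed new method: a redox-neutral, halide-free Pd(0)/Ag(I) dual-catalytic CO2 extrusion from a benzyl arenecarboxylate, in which Pd(0)/DPEphos ionises the benzylic C–O bond of 12 (a 2,6-disubstituted benzoate is a good leaving group and the 2,4-dialkoxy pattern stabilises the η3-benzyl) to give 13, silver (entered as AgOAc) takes up the carboxylate as 14, whose carboxyl group is twisted out of conjugation by two ortho substituents and sits on an ipso carbon activated by ortho-OBn and para-OMe so that it loses CO2 to give arylsilver 15, 15 transmetalates onto 13 to give 16 and return 14, and reductive elimination, accelerated by the wide bite angle, forms the aryl–CH2 bond only at the carbon that carried the carboxyl group (the benzyl ligand has no β-hydrogen and no halide is present to precipitate silver); the closest known reaction types are the intramolecular decarboxylative allylation of allyl nitro- or polyfluorobenzoates, Pd/Ag decarboxylative biaryl coupling of ortho-alkoxybenzoic acids and Pd-catalysed cross-coupling of benzylic esters, but their merger on an electron-rich benzyl benzoate to give a diarylmethane has not been shown.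

**Step 9**
Reactants: 17 bis(2-(benzyloxy)-6-{2-[4-(benzyloxy)-3-methoxyphenyl]ethyl}-4-methoxyphenyl)methane
Product: 18 2,2'-methylenebis{3-[2-(4-hydroxy-3-methoxyphenyl)ethyl]-5-methoxyphenol} (target)
Conditions: H2 (1 atm), 10 % Pd/C, EtOAc/MeOH 1:1, rt
Reagents that add atoms: none
Why: Catalytic hydrogenolysis cleaves all four aryl benzyl ethers, while the aryl methyl ethers, the diarylmethane and the bibenzyl C–C bonds are inert and no stereocentre is involved.

**Compound list**
1 | methyl 2,4-dihydroxy-6-methylbenzoate (methyl orsellinate) | COC(=O)c1c(C)cc(O)cc1O | starting material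
2 | methyl 2-hydroxy-4-methoxy-6-methylbenzoate | COC(=O)c1c(C)cc(OC)cc1O | intermediate
3 | methyl 2-(benzyloxy)-4-methoxy-6-methylbenzoate | COC(=O)c1c(C)cc(OC)cc1OCc1ccccc1 | intermediate
4 | [4-(benzyloxy)-3-methoxyphenyl]methanol | OCc1ccc(OCc2ccccc2)c(OC)c1 | starting material
5 | 1-(benzyloxy)-4-(bromomethyl)-2-methoxybenzene | BrCc1ccc(OCc2ccccc2)c(OC)c1 | intermediate
6 | {[3-(benzyloxy)-5-methoxy-2-(methoxycarbonyl)phenyl]methyl}lithium (benzylic lithium species, not isolated) | [Li]Cc1cc(OC)cc(OCc2ccccc2)c1C(=O)OC | intermediate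
7 | methyl 2-(benzyloxy)-6-{2-[4-(benzyloxy)-3-methoxyphenyl]ethyl}-4-methoxybenzoate | COC(=O)c1c(CCc2ccc(OCc3ccccc3)c(OC)c2)cc(OC)cc1OCc1ccccc1 | intermediate
8 | (2-(benzyloxy)-6-{2-[4-(benzyloxy)-3-methoxyphenyl]ethyl}-4-methoxyphenyl)methanol | OCc1c(CCc2ccc(OCc3ccccc3)c(OC)c2)cc(OC)cc1OCc1ccccc1 | intermediate
9 | potassium 2-(benzyloxy)-6-{2-[4-(benzyloxy)-3-methoxyphenyl]ethyl}-4-methoxybenzoate (not isolated) | [K+].[O-]C(=O)c1c(CCc2ccc(OCc3ccccc3)c(OC)c2)cc(OC)cc1OCc1ccccc1 | intermediate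
10 | 2-(benzyloxy)-6-{2-[4-(benzyloxy)-3-methoxyphenyl]ethyl}-4-methoxybenzoic acid | OC(=O)c1c(CCc2ccc(OCc3ccccc3)c(OC)c2)cc(OC)cc1OCc1ccccc1 | intermediate
11 | triphenylphosphonium ether of 8 paired with the carboxylate of 10 (alkoxyphosphonium carboxylate, not isolated) | [O-]C(=O)c1c(CCc2ccc(OCc3ccccc3)c(OC)c2)cc(OC)cc1OCc1ccccc1.c1ccc(cc1)[P+](c1ccccc1)(c1ccccc1)OCc1c(CCc2ccc(OCc3ccccc3)c(OC)c2)cc(OC)cc1OCc1ccccc1 | intermediate
12 | (2-(benzyloxy)-6-{2-[4-(benzyloxy)-3-methoxyphenyl]ethyl}-4-methoxyphenyl)methyl 2-(benzyloxy)-6-{2-[4-(benzyloxy)-3-methoxyphenyl]ethyl}-4-methoxybenzoate | O=C(OCc1c(CCc2ccc(OCc3ccccc3)c(OC)c2)cc(OC)cc1OCc1ccccc1)c1c(CCc2ccc(OCc3ccccc3)c(OC)c2)cc(OC)cc1OCc1ccccc1 | intermediate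
13 | benzylpalladium(II) carboxylate from oxidative addition of 12 (DPEphos on Pd not drawn, not isolated) | O=C(O[Pd]Cc1c(CCc2ccc(OCc3ccccc3)c(OC)c2)cc(OC)cc1OCc1ccccc1)c1c(CCc2ccc(OCc3ccccc3)c(OC)c2)cc(OC)cc1OCc1ccccc1 | intermediate
14 | silver(I) 2-(benzyloxy)-6-{2-[4-(benzyloxy)-3-methoxyphenyl]ethyl}-4-methoxybenzoate (not isolated) | [Ag+].[O-]C(=O)c1c(CCc2ccc(OCc3ccccc3)c(OC)c2)cc(OC)cc1OCc1ccccc1 | intermediate
15 | (2-(benzyloxy)-6-{2-[4-(benzyloxy)-3-methoxyphenyl]ethyl}-4-methoxyphenyl)silver (not isolated) | [Ag]c1c(CCc2ccc(OCc3ccccc3)c(OC)c2)cc(OC)cc1OCc1ccccc1 | intermediate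
16 | aryl(benzyl)palladium(II) carrying both halves (DPEphos on Pd not drawn, not isolated) | COc1cc(OCc2ccccc2)c([Pd]Cc2c(OCc3ccccc3)cc(OC)cc2CCc2ccc(OCc3ccccc3)c(OC)c2)c(CCc2ccc(OCc3ccccc3)c(OC)c2)c1 | intermediate
17 | bis(2-(benzyloxy)-6-{2-[4-(benzyloxy)-3-methoxyphenyl]ethyl}-4-methoxyphenyl)methane | COc1cc(OCc2ccccc2)c(Cc2c(OCc3ccccc3)cc(OC)cc2CCc2ccc(OCc3ccccc3)c(OC)c2)c(CCc2ccc(OCc3ccccc3)c(OC)c2)c1 | intermediate
18 | 2,2'-methylenebis{3-[2-(4-hydroxy-3-methoxyphenyl)ethyl]-5-methoxyphenol} (achiral) | COc1cc(O)c(Cc2c(O)cc(OC)cc2CCc2ccc(O)c(OC)c2)c(CCc2ccc(O)c(OC)c2)c1 | target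

**Total step count:** 9. **Longest linear sequence:** 7 steps (1 → 2 → 3 → 7 → 8 or 10 → 12 → 17 → 18).

**Three steps most likely to fail**

**Step 8 (the proposed new step).** The risks are:
- protodemetalation of 15 by traces of water;
- slow ionisation of the di-ortho-substituted benzylic ester;
- Pd(0)/Ag(I) redox interference.

The fallback uses only known chemistry, sets out from 8 and 10 and comes back at 17. Acid 10 undergoes transition-metal-free decarboxylative ipso-iodination (I2, K3PO4, MeCN, 100 °C) to give 1-(benzyloxy)-3-{2-[4-(benzyloxy)-3-methoxyphenyl]ethyl}-2-iodo-5-methoxybenzene F1, which keeps the regiochemistry fixed. Alcohol 8 is oxidised (MnO2, CH2Cl2, rt) to 2-(benzyloxy)-6-{2-[4-(benzyloxy)-3-methoxyphenyl]ethyl}-4-methoxybenzaldehyde F2. Iodine–lithium exchange on F1 (n-BuLi, THF, −78 °C) gives (2-(benzyloxy)-6-{2-[4-(benzyloxy)-3-methoxyphenyl]ethyl}-4-methoxyphenyl)lithium F3. This adds to F2 and, after an NH4Cl quench, gives bis(2-(benzyloxy)-6-{2-[4-(benzyloxy)-3-methoxyphenyl]ethyl}-4-methoxyphenyl)methanol F4. Ionic hydrogenation of this strongly stabilised diarylcarbinol (Et3SiH, TFA, CH2Cl2, −40 to 0 °C) gives 17.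

**Step 4.** The risks are:
- self-condensation of 6;
- proton transfer from product 7 to 6 followed by double alkylation;
- decomposition of the labile bromide 5.

The fallback sets out from 4 and comes back at 7. It forms the aryl–CH2 bond instead of the CH2–CH2 bond and needs no toluate anion. Alcohol 4 is oxidised (MnO2, CH2Cl2) to 4-(benzyloxy)-3-methoxybenzaldehyde F5. Wittig methylenation (Ph3PCH3Br, KOt-Bu, THF) gives 1-(benzyloxy)-4-ethenyl-2-methoxybenzene F6. Hydroboration (9-BBN-H, THF, rt) gives 9-{2-[4-(benzyloxy)-3-methoxyphenyl]ethyl}-9-borabicyclo[3.3.1]nonane F7. In parallel, bought-in methyl 2,6-dihydroxy-4-methoxybenzoate F8 is mono-benzylated (BnBr 1.0 equiv, K2CO3, acetone, reflux) to methyl 2-(benzyloxy)-6-hydroxy-4-methoxybenzoate F9. Triflation (Tf2O, pyridine, CH2Cl2, 0 °C) gives methyl 2-(benzyloxy)-4-methoxy-6-[(trifluoromethanesulfonyl)oxy]benzoate F10. B-alkyl Suzuki–Miyaura coupling of F7 with F10 (PdCl2(dppf), K3PO4, THF/DMF/H2O, 60 °C) gives 7 directly.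

**Step 7.** The risk is that 11 ionises to the 2,4-dialkoxybenzyl cation, which then alkylates arenes (Friedel–Crafts self-alkylation) or the hydrazide nitrogen.

The fallback sets out from 8 and 10 and comes back at 12. It makes the acyl C–O bond under basic conditions instead of the alkyl C–O bond. Acid 10 is converted ((COCl)2, cat. DMF, CH2Cl2, 0 °C) into 2-(benzyloxy)-6-{2-[4-(benzyloxy)-3-methoxyphenyl]ethyl}-4-methoxybenzoyl chloride F11. Alcohol 8 is deprotonated (NaH, THF, 0 °C) to sodium (2-(benzyloxy)-6-{2-[4-(benzyloxy)-3-methoxyphenyl]ethyl}-4-methoxyphenyl)methanolate F12. Adding F11 to F12 (THF, 0 °C to rt) gives 12.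

**Further compounds**
F1 | step 8 | 1-(benzyloxy)-3-{2-[4-(benzyloxy)-3-methoxyphenyl]ethyl}-2-iodo-5-methoxybenzene | Ic1c(CCc2ccc(OCc3ccccc3)c(OC)c2)cc(OC)cc1OCc1ccccc1
F2 | step 8 | 2-(benzyloxy)-6-{2-[4-(benzyloxy)-3-methoxyphenyl]ethyl}-4-methoxybenzaldehyde | O=Cc1c(CCc2ccc(OCc3ccccc3)c(OC)c2)cc(OC)cc1OCc1ccccc1
F3 | step 8 | (2-(benzyloxy)-6-{2-[4-(benzyloxy)-3-methoxyphenyl]ethyl}-4-methoxyphenyl)lithium | [Li]c1c(CCc2ccc(OCc3ccccc3)c(OC)c2)cc(OC)cc1OCc1ccccc1
F4 | step 8 | bis(2-(benzyloxy)-6-{2-[4-(benzyloxy)-3-methoxyphenyl]ethyl}-4-methoxyphenyl)methanol | OC(c1c(CCc2ccc(OCc3ccccc3)c(OC)c2)cc(OC)cc1OCc1ccccc1)c1c(CCc2ccc(OCc3ccccc3)c(OC)c2)cc(OC)cc1OCc1ccccc1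
F5 | step 4 | 4-(benzyloxy)-3-methoxybenzaldehyde | O=Cc1ccc(OCc2ccccc2)c(OC)c1
F6 | step 4 | 1-(benzyloxy)-4-ethenyl-2-methoxybenzene | C=Cc1ccc(OCc2ccccc2)c(OC)c1
F7 | step 4 | 9-{2-[4-(benzyloxy)-3-methoxyphenyl]ethyl}-9-borabicyclo[3.3.1]nonane | COc1cc(CCB2C3CCCC2CCC3)ccc1OCc1ccccc1
F8 | step 4 | methyl 2,6-dihydroxy-4-methoxybenzoate (bought in) | COC(=O)c1c(O)cc(OC)cc1O
F9 | step 4 | methyl 2-(benzyloxy)-6-hydroxy-4-methoxybenzoate | COC(=O)c1c(O)cc(OC)cc1OCc1ccccc1
F10 | step 4 | methyl 2-(benzyloxy)-4-methoxy-6-[(trifluoromethanesulfonyl)oxy]benzoate | COC(=O)c1c(OS(=O)(=O)C(F)(F)F)cc(OC)cc1OCc1ccccc1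
F11 | step 7 | 2-(benzyloxy)-6-{2-[4-(benzyloxy)-3-methoxyphenyl]ethyl}-4-methoxybenzoyl chloride | ClC(=O)c1c(CCc2ccc(OCc3ccccc3)c(OC)c2)cc(OC)cc1OCc1ccccc1
F12 | step 7 | sodium (2-(benzyloxy)-6-{2-[4-(benzyloxy)-3-methoxyphenyl]ethyl}-4-methoxyphenyl)methanolate | [Na+].[O-]Cc1c(CCc2ccc(OCc3ccccc3)c(OC)c2)cc(OC)cc1OCc1ccccc1
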